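## Structural features

The target is a flavonol, a 4H-chromen-4-one in which the phloroglucinol-type ring A (C4a, C5, C6, C7, C8, C8a) is fused to the pyranone ring C, which carries the 3-hydroxyl and, on C2, the 4-hydroxyphenyl ring B. A 4-hydroxybenzyl group is joined through a single CH2 to C8, so that ring A bears oxygen on C5, C7 and C8a, carbon on C4a and C8, and hydrogen only on C6. The molecule has no stereocentre. The fragile elements are the 3-hydroxy-4-pyranone enol, which is degraded by oxidants in base, the five free hydroxyl groups, and the electron-rich diarylmethane CH2, which can be oxidised or can give up its benzyl group under strong acid. Strong acid can in addition open and reclose ring C (Wessely–Moser isomerisation), which would carry the benzyl group from C8 to C6. The real difficulty is therefore regiochemical: exactly one benzyl group has to stand on C8 and none on C6, and ring C has to be closed through the oxygen that lies next to that benzyl group. The key step exploits the alternating oxygen pattern of ring A, which is that of a folded polyketide: C8a, C8, C7, C6, C5 and C4a correspond to carbons 1 to 6 of a 3,5,7-triketo ester with the benzyl group on carbon 2 and the cinnamoyl carbonyl (C4) on carbon 7. Ring A can thus be closed between C4a and C8a by a Claisen condensation of a chain that is kept masked as a 3-benzyl-4-hydroxy-2-pyrone until that moment.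

## Logic of the disconnections

**15 back to 14.** The four aryl O–H bonds (at O5, O7, O4' and on the benzyl ring) are traced back to O–CH2Ph bonds. The free pentahydroxy compound is the most fragile one of the route and is released last. Benzyl ethers leave without Lewis or protic acid, so neither the C8 benzyl group nor ring C is endangered. The gain is that every earlier compound is a neutral ether that is easy to purify. The forward hydrogenolysis must cleave four ethers and spare the C2=C3 bond and the C8–CH2–aryl bonds.

**14 back to 12.** The C3–O bond is cut. The carbon that becomes C3 is an olefinic CH of the cinnamoyl unit during the folding, so its oxygen cannot be carried through the key step. A direct alkaline peroxide closure of 10 to 14 is not relied on, because a chalcone with a second ortho substituent tends to close to a five-membered ring instead. The gain is that 12 follows from 10 by a simple oxidative cyclisation. The forward step must deliver one oxygen atom to the C2=C3 bond, through 13, in the presence of two electron-rich rings and several benzylic CH2 groups.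

**12 back to 10.** The O1–C2 bond and the C2=C3 unsaturation are cut, which opens ring C. The gain is that rings A and B are then linked only by a three-carbon enone. The forward oxidative closure, through 11, demands that only one of the two oxygens ortho to the acyl group is free and that it is the one beside the benzyl group.

**10 back to 9.** The two O–CH2Ph bonds on the oxygens that become O7 and O5 are cut. This is the point at which the two ortho oxygens are told apart. The gain is that 9 is exactly what the folding step delivers, so no protecting group on ring A has to survive that step. The forward alkylation must leave untouched the hydroxyl wedged between the acyl group and the benzyl CH2.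

**9 back to 7.** The C4a–C8a bond of ring A is cut, and the oxygen on C8a is traced back to a lactone carbonyl. This is the key disconnection: the pentasubstituted benzene becomes a monocyclic pyrone with a keto side chain, and the position of the benzyl group is fixed by connectivity instead of by an aromatic substitution. The forward step must open the lactone to 8 and fold it in the Claisen sense and not in the aldol sense.

**7 back to 4 and 6.** The C4–C4a bond (ketone carbon to side-chain methylene) is cut. This divides the molecule into two pieces of similar size. The forward step needs a dianion that reacts at its methyl terminus, adds to the acyl carbon and not to the β-carbon of the enone, and is not quenched by its own product.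

**4 back to 1 and 2.** The bond between C8 and the benzyl CH2 is cut. In 1 the carbon between the two oxygenated carbons is the only nucleophilic ring carbon, so exactly one benzyl group can be introduced. The forward step must reduce 3 before it captures a second molecule of 1.

**6 back to 2 and 5.** The olefin that becomes C2=C3 is cut. Both aryl groups of the target then come from the same aldehyde 2. The forward olefination must give the E isomer.

## Other disconnections considered

Alternative 1: The cut is the C3–C4 bond of ring C. In the forward direction samarium diiodide A3 would reduce the aromatic aldehyde of the aryl ether dialdehyde 2-[1-(4-methoxyphenyl)-2-oxoethoxy]-4,6-dimethoxy-3-(4-methoxybenzyl)benzaldehyde A2 to a ketyl radical anion. Addition of that radical to the neighbouring aliphatic aldehyde would close ring C as the flavan-3,4-diol 5,7-dimethoxy-8-(4-methoxybenzyl)-2-(4-methoxyphenyl)chromane-3,4-diol A1.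
- In its favour: the oxygen on C3 is built in during the ring closure, under the neutral reducing conditions of A3. No late oxidation of a flavone by an electrophilic oxidant is needed, and on this point the alternative is better than the chosen plan.
- Against it, on mechanism: the aliphatic aldehyde of A2 carries an aryloxy group on its α-carbon, and electron transfer from A3 to such a carbonyl is expected to expel the aryloxide. The aromatic aldehyde of A2 is doubly ortho-substituted and electron-rich, hence a poor electron acceptor. A2 is also an enolisable α-aryl-α-aryloxy aldehyde that would be hard to handle.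
- Against it, on structure: A1 stands two oxidation levels (four hydrogens) below the target, and its three stereocentres would be made only to be destroyed. The pentasubstituted ring A with the benzyl group on C8 still has to be prepared first, and the two ortho oxygens still have to be told apart when the ether of A2 is made. On that central problem the alternative is no better than the chosen plan.
- On step economy it is clearly longer: the aromatic part, the dialdehyde and the later oxidations all need steps of their own. The methyl ethers of A1 would also call for a Lewis-acid dealkylation at the end.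

Alternative 2: The cut removes four bonds of ring A (C8–C8a, C7–C8, C5–C6 and C4a–C5). In the forward direction irradiation of the diazo ketone 6-[2-diazo-3-(4-methoxyphenyl)propanoyl]-3-methoxy-2-(4-methoxyphenyl)-4H-pyran-4-one A5 would trigger a Wolff rearrangement. Ketene–alkyne cycloaddition with ethoxyacetylene A6, four-electron ring opening and 6π closure would then give 7-ethoxy-5-hydroxy-3-methoxy-8-(4-methoxybenzyl)-2-(4-methoxyphenyl)-4H-chromen-4-one A4.
- In its favour: the benzyl group on C8, the free hydroxyl on C5 and the ether on C7 follow from the mechanism without any regiochemical choice. The C3 oxygen is present from the start. On both points the alternative is better than the chosen plan, and it forms four bonds in one operation against one. A6 is a single commercial reagent, which is equal to the simplicity of the reagents of the chosen plan.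
- Against it, on the precursor: A5 is a 2,3,6-trisubstituted 4-pyranone that needs a multi-step synthesis of its own. Its diazo group must be placed on a carbon that already carries a benzyl group, which calls for a deacylative diazo transfer.
- Against it, on mechanism: the pyranone of A5 and the chromone of A4 absorb light and have photochemistry of their own, which would compete with the Wolff step. The 6π closure has to use a double bond of the cross-conjugated pyranone, a less willing partner than a simple alkene. A6 is volatile and acid-sensitive and would have to be used in excess.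
- Against it, at the end: the ethyl and methyl ethers of A4 can only be removed with a strong Lewis acid, the operation that the chosen plan avoids.
- Overall it is the equal or the better of the chosen plan in structural control. It is weaker in the accessibility of its precursor and in the safety of the end game, and probably longer.

Alternative 3: The cut is C8–C8a and C4a–C5. In the forward direction the benzyl-substituted ketene acetal diene trimethyl{[1,3-dimethoxy-5-(4-methoxyphenyl)penta-1,3-dien-1-yl]oxy}silane A8 would add to methyl 3-bromopropiolate A9 in a Diels–Alder reaction. Aromatisation with loss of the acetal methoxy group would give methyl 2-bromo-6-hydroxy-4-methoxy-3-(4-methoxybenzyl)benzoate A7.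
- In its favour: the polarity of A8 and A9 fixes the regiochemistry. C8a is marked as a bromide while C5 carries the free hydroxyl, so the two positions ortho to C4a cannot be confused. On this point the alternative is better than the chosen plan, which has to rely on a selective alkylation. The reaction class is thermal and robust.
- Against it, on structure: A7 contains ring A only. The C4 ketone, all of ring C, ring B and the C3 oxygen remain to be added.
- Against it, on mechanism: the C8a–O bond would have to be made at a bromide flanked by an ester and a benzyl group, a doubly ortho-hindered position. A8 carries a substituent on its nucleophilic terminus, which slows the cycloaddition, and it must be made in several steps. A9 is a lachrymatory and thermally labile haloalkyne that would have to be prepared shortly before use.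
- On step economy it is the longest of the four plans. The chosen plan delivers ring A already joined to the complete three-carbon bridge and ring B.

Key step: step 4

Remark on protecting groups: the aryl ethers carried through the route are benzyl ethers and not methyl ethers, so that the last step is a hydrogenolysis and not a Lewis-acid dealkylation. The bond and the ring formed in the key step, and the skeletons of its precursor 7 and its product 9, are unchanged by this choice.

Remark on the atom mapping of the key step: chain carbon 6 of 8 becomes C4a and the former lactone carbonyl carbon becomes C8a. The benzyl-bearing carbon therefore ends on C8, between the oxygens on C8a and C7.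

Remark on drawing: 7 and 8 are drawn as keto tautomers, although both should be largely enolised. Equivalents are proposed amounts.

## Steps

Step 1
Reactants: 1 triacetic acid lactone (4-hydroxy-6-methyl-2H-pyran-2-one); 2 4-(benzyloxy)benzaldehyde
Product: 4 3-[4-(benzyloxy)benzyl]-4-hydroxy-6-methyl-2H-pyran-2-one, via alkylidene pyrandione 3 (not isolated)
Conditions: Hantzsch ester (diethyl 2,6-dimethyl-1,4-dihydropyridine-3,5-dicarboxylate, 1.1 equiv), L-proline (20 mol%), CH2Cl2–EtOH, rt
Reagents that add atoms: none
Why: Knoevenagel condensation at C3 of the pyrone, its only nucleophilic carbon, gives the strongly electrophilic alkylidene 3, which the Hantzsch ester should reduce by conjugate hydride transfer faster than a second pyrone can add (three-component reductive alkylation of cyclic 1,3-dicarbonyl compounds); one benzyl group is installed and no stereocentre arises.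

Step 2
Reactants: 2 4-(benzyloxy)benzaldehyde; 5 diethyl [2-(methoxy(methyl)amino)-2-oxoethyl]phosphonate
Product: 6 (E)-3-[4-(benzyloxy)phenyl]-N-methoxy-N-methylprop-2-enamide
Conditions: NaH, THF, 0 °C to rt; aq NH4Cl
Reagents that add atoms: none
Why: Horner–Wadsworth–Emmons olefination with an amide-stabilised phosphonate anion, which is reliably E-selective with aromatic aldehydes, gives the Weinreb amide directly from the same aldehyde that supplies the benzyl group.

Step 3
Reactants: 4 3-[4-(benzyloxy)benzyl]-4-hydroxy-6-methyl-2H-pyran-2-one; 6 (E)-3-[4-(benzyloxy)phenyl]-N-methoxy-N-methylprop-2-enamide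
Product: 7 3-[4-(benzyloxy)benzyl]-6-[(E)-4-(4-(benzyloxy)phenyl)-2-oxobut-3-en-1-yl]-4-hydroxy-2H-pyran-2-one
Conditions: LiN(iPr)2 (2.5 equiv), THF, −78 to −40 °C; then 6, −78 to −20 °C; cold 1 M HCl
Reagents that add atoms: none
Why: Two equivalents of base remove the acidic 4-OH proton and then one proton of the 6-methyl group, and the hard terminal carbanion of this dianion adds to the amide carbonyl (acylation of 4-hydroxy-6-methyl-2-pyrone dianions; Weinreb ketone synthesis). The chelated tetrahedral adduct should persist until the acid quench, so the acidic product can neither quench unreacted dianion nor be attacked a second time, and the E olefin is not touched.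

Step 4
Reactants: 7 3-[4-(benzyloxy)benzyl]-6-[(E)-4-(4-(benzyloxy)phenyl)-2-oxobut-3-en-1-yl]-4-hydroxy-2H-pyran-2-one
Product: 9 (E)-1-{3-[4-(benzyloxy)benzyl]-2,4,6-trihydroxyphenyl}-3-[4-(benzyloxy)phenyl]prop-2-en-1-one, via triketo ester 8 (not isolated)
Conditions: Mg(OMe)2 (8 equiv), MeOH–THF, reflux, argon; ice-cold 1 M HCl; crude 9 taken directly into step 5
Reagents that add atoms: none
Why: Methoxide adds to the lactone carbonyl of 7 and the ring oxygen leaves as the enolate of a new ketone, which unmasks triketo ester 8 as its magnesium chelate. Within the chelate the carbon between the C5 and C7 carbonyls of the chain (chain C6, the methylene next to the cinnamoyl ketone) attacks the magnesium-activated ester carbonyl (chain C1) and methoxide is expelled, an intramolecular Claisen (Dieckmann-type) condensation; the resulting cyclohexane-1,3,5-trione should enolise at once to the phloroglucinol and be held as a magnesium phenolate, which makes the closure irreversible. The closest known reaction type is the Mg(OMe)2 recyclisation of 6-(2-oxoalkyl)-4-hydroxy-2-pyrones and of 3,5,7-triketo esters to acylphloroglucinols. Ring A is closed in the 6-exo-trig mode at the ester carbonyl (enolexo for the C6=C7 enolate), and the bond formed is C4a–C8a in flavone numbering. No stereocentre is created, and the labile one at chain C2 of 8 disappears on aromatisation. The selectivity needed is Claisen over aldol folding: divalent magnesium ties the 1,3-dicarbonyl pairs into chelates that present C6 to the activated ester, and the alternative aldol attack of chain C2 on the C7 ketone would give a quaternary carbon carrying benzyl and ester that cannot aromatise and should therefore revert. Additions of methoxide or of an enol oxygen to the enone are reversible and should drain into the phenolate, so the E double bond is retained. Because the benzyl group sits on chain C2 from the outset, it can only end on C8, next to the oxygen on C8a.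

Step 5
Reactants: 9 (E)-1-{3-[4-(benzyloxy)benzyl]-2,4,6-trihydroxyphenyl}-3-[4-(benzyloxy)phenyl]prop-2-en-1-one
Product: 10 (E)-1-{4,6-bis(benzyloxy)-3-[4-(benzyloxy)benzyl]-2-hydroxyphenyl}-3-[4-(benzyloxy)phenyl]prop-2-en-1-one
Conditions: BnBr (2.1 equiv), K2CO3 (2.5 equiv), DMF, 0 °C to rt, argon
Reagents that add atoms: benzyl bromide, BrCc1ccccc1
Why: Williamson etherification with a limited amount of halide should take the most acidic 4'-hydroxyl (para to the acyl group) first and then the 6'-hydroxyl, which has an open flank, while the 2'-hydroxyl wedged between the acyl group and the benzyl CH2 stays behind as the buttressed, chelated phenol, as in the partial O-alkylation of C-alkylated phloroacylphenones. Any flavanone formed from 9 during the work-up of step 4 should reopen to the chalcone phenoxide under these basic conditions, so the material is expected to converge on 10.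

Step 6
Reactants: 10 (E)-1-{4,6-bis(benzyloxy)-3-[4-(benzyloxy)benzyl]-2-hydroxyphenyl}-3-[4-(benzyloxy)phenyl]prop-2-en-1-one
Product: 12 5,7-bis(benzyloxy)-8-[4-(benzyloxy)benzyl]-2-[4-(benzyloxy)phenyl]-4H-chromen-4-one, via flavanone 11 (not isolated)
Conditions: I2 (10 mol%), DMSO, 120 °C
Reagents that add atoms: none
Why: The single free phenol, the one beside the benzyl group, adds to the enone to give flavanone 11, which iodine dehydrogenates by α-iodination and loss of HI while DMSO reoxidises HI to I2 (iodine–DMSO oxidative cyclisation of 2'-hydroxychalcones); with only this oxygen free, ring C can close only so that the benzyl group stands on C8.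

Step 7
Reactants: 12 5,7-bis(benzyloxy)-8-[4-(benzyloxy)benzyl]-2-[4-(benzyloxy)phenyl]-4H-chromen-4-one
Product: 14 5,7-bis(benzyloxy)-8-[4-(benzyloxy)benzyl]-2-[4-(benzyloxy)phenyl]-3-hydroxy-4H-chromen-4-one, via flavone epoxide 13 (not isolated)
Conditions: DMDO (acetone solution, 3 equiv), CH2Cl2, 0 °C to rt, dark; then p-TsOH·H2O (cat.), CH2Cl2, rt
Reagents that add atoms: dimethyldioxirane, CC1(C)OO1
Why: The dioxirane transfers oxygen to the enol-ether-like C2=C3 bond of the chromone (dioxirane epoxidation of flavones), and acid opens epoxide 13 at C2 to an oxocarbenium ion that loses the C3 proton to give the 3-hydroxyflavone. The neutral, metal-free oxidant should leave the fully etherified rings and the benzylic CH2 groups alone.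

Step 8
Reactants: 14 5,7-bis(benzyloxy)-8-[4-(benzyloxy)benzyl]-2-[4-(benzyloxy)phenyl]-3-hydroxy-4H-chromen-4-one
Product: 15 8-C-p-hydroxybenzylkaempferol (3,5,7-trihydroxy-8-(4-hydroxybenzyl)-2-(4-hydroxyphenyl)-4H-chromen-4-one)
Conditions: H2 (1 atm), 10% Pd/C, THF–MeOH, rt
Reagents that add atoms: none
Why: Catalytic hydrogenolysis cleaves the four O–benzyl bonds, whereas the aryl–CH2–aryl bonds and the chromone enol double bond should not be reduced at one atmosphere and room temperature. No acid is present, so neither benzyl migration nor ring-C reopening can move the substituent from C8.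

## Compound list

1 | triacetic acid lactone (4-hydroxy-6-methyl-2H-pyran-2-one) | Cc1cc(O)cc(=O)o1 | starting material
2 | 4-(benzyloxy)benzaldehyde | O=Cc1ccc(OCc2ccccc2)cc1 | starting material
3 | 3-[4-(benzyloxy)benzylidene]-6-methyl-2H-pyran-2,4(3H)-dione (either olefin geometry) | CC1=CC(=O)C(=Cc2ccc(OCc3ccccc3)cc2)C(=O)O1 | intermediate (not isolated)
4 | 3-[4-(benzyloxy)benzyl]-4-hydroxy-6-methyl-2H-pyran-2-one | Cc1cc(O)c(Cc2ccc(OCc3ccccc3)cc2)c(=O)o1 | intermediate
5 | diethyl [2-(methoxy(methyl)amino)-2-oxoethyl]phosphonate | CCOP(=O)(CC(=O)N(C)OC)OCC | starting material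
6 | (E)-3-[4-(benzyloxy)phenyl]-N-methoxy-N-methylprop-2-enamide | CON(C)C(=O)/C=C/c1ccc(OCc2ccccc2)cc1 | intermediate
7 | 3-[4-(benzyloxy)benzyl]-6-[(E)-4-(4-(benzyloxy)phenyl)-2-oxobut-3-en-1-yl]-4-hydroxy-2H-pyran-2-one | O=C(/C=C/c1ccc(OCc2ccccc2)cc1)Cc1cc(O)c(Cc2ccc(OCc3ccccc3)cc2)c(=O)o1 | intermediate
8 | methyl (E)-2-[4-(benzyloxy)benzyl]-9-[4-(benzyloxy)phenyl]-3,5,7-trioxonon-8-enoate (racemic at C2, triketo tautomer drawn) | COC(=O)C(Cc1ccc(OCc2ccccc2)cc1)C(=O)CC(=O)CC(=O)/C=C/c1ccc(OCc2ccccc2)cc1 | intermediate (not isolated)
9 | (E)-1-{3-[4-(benzyloxy)benzyl]-2,4,6-trihydroxyphenyl}-3-[4-(benzyloxy)phenyl]prop-2-en-1-one | O=C(/C=C/c1ccc(OCc2ccccc2)cc1)c1c(O)cc(O)c(Cc2ccc(OCc3ccccc3)cc2)c1O | intermediate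
10 | (E)-1-{4,6-bis(benzyloxy)-3-[4-(benzyloxy)benzyl]-2-hydroxyphenyl}-3-[4-(benzyloxy)phenyl]prop-2-en-1-one | O=C(/C=C/c1ccc(OCc2ccccc2)cc1)c1c(OCc2ccccc2)cc(OCc2ccccc2)c(Cc2ccc(OCc3ccccc3)cc2)c1O | intermediate
11 | 5,7-bis(benzyloxy)-8-[4-(benzyloxy)benzyl]-2-[4-(benzyloxy)phenyl]-2,3-dihydro-4H-chromen-4-one (racemic at C2) | O=C1CC(c2ccc(OCc3ccccc3)cc2)Oc2c(Cc3ccc(OCc4ccccc4)cc3)c(OCc3ccccc3)cc(OCc3ccccc3)c21 | intermediate (not isolated)
12 | 5,7-bis(benzyloxy)-8-[4-(benzyloxy)benzyl]-2-[4-(benzyloxy)phenyl]-4H-chromen-4-one | O=c1cc(-c2ccc(OCc3ccccc3)cc2)oc2c(Cc3ccc(OCc4ccccc4)cc3)c(OCc3ccccc3)cc(OCc3ccccc3)c12 | intermediate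
13 | 2,3-epoxide of 12: 4,6-bis(benzyloxy)-3-[4-(benzyloxy)benzyl]-1a-[4-(benzyloxy)phenyl]-1a,7a-dihydro-7H-oxireno[2,3-b]chromen-7-one (racemic, oxirane necessarily cis-fused) | O=C1C2OC2(c2ccc(OCc3ccccc3)cc2)Oc2c(Cc3ccc(OCc4ccccc4)cc3)c(OCc3ccccc3)cc(OCc3ccccc3)c21 | intermediate (not isolated)
14 | 5,7-bis(benzyloxy)-8-[4-(benzyloxy)benzyl]-2-[4-(benzyloxy)phenyl]-3-hydroxy-4H-chromen-4-one | O=c1c(O)c(-c2ccc(OCc3ccccc3)cc2)oc2c(Cc3ccc(OCc4ccccc4)cc3)c(OCc3ccccc3)cc(OCc3ccccc3)c12 | intermediate
15 | 8-C-p-hydroxybenzylkaempferol | O=c1c(O)c(-c2ccc(O)cc2)oc2c(Cc3ccc(O)cc3)c(O)cc(O)c12 | target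

## Step count and least certain steps

Total step count: 8. Longest linear sequence: 7 (steps 1, 3, 4, 5, 6, 7, 8); step 2 is a one-step branch.

**Step 4 (key step).** The pyrone is doubly deprotonated and hindered at C3, so its methanolysis could be incomplete, with lactone reclosure outrunning the Claisen closure. On acidification the trihydroxychalcone may also isomerise partly to flavanones; step 5 is expected to correct this, but it complicates handling.
Fallback, from 2 to 10: 2 would be reduced with NaBH4 in MeOH to [4-(benzyloxy)phenyl]methanol F1. Under acid catalysis (p-TsOH, dioxane, 60 °C) F1 would benzylate an excess of commercial 2',4',6'-trihydroxyacetophenone in a Friedel–Crafts reaction, to give 1-{3-[4-(benzyloxy)benzyl]-2,4,6-trihydroxyphenyl}ethan-1-one F2. Selective O-benzylation of F2 as in step 5 would give 1-{4,6-bis(benzyloxy)-3-[4-(benzyloxy)benzyl]-2-hydroxyphenyl}ethan-1-one F3. Claisen–Schmidt condensation of F3 with a second portion of 2 (KOH, EtOH) would then give 10, where the route is rejoined. The price is statistical control of mono- against bis-C-benzylation, which the pyrone route avoids.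

**Step 3.** The delocalised dianion could add in conjugate fashion to the cinnamoyl acceptor, or proton transfer could stall the acylation if the tetrahedral adduct collapses early.
Fallback, from 4 (with 2) to 7: 2 would be homologated with (triphenylphosphoranylidene)acetaldehyde (toluene, 80 °C) to (E)-3-[4-(benzyloxy)phenyl]prop-2-enal F4. The dianion of 4 would be added to the aldehyde carbonyl of F4 at −78 °C to give racemic 3-[4-(benzyloxy)benzyl]-6-[(E)-4-(4-(benzyloxy)phenyl)-2-hydroxybut-3-en-1-yl]-4-hydroxy-2H-pyran-2-one F5. Oxidation of the allylic alcohol of F5 with MnO2 in CH2Cl2 would give 7, where the route is rejoined.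

**Step 5.** Site selectivity between the two chelating hydroxyls could be lost, or over-alkylation or C-benzylation at the free ring carbon could occur. Loss of site selectivity would later place the benzyl group partly on C6.
Fallback, from 9 to 10: 9 would be benzylated exhaustively (excess BnBr, K2CO3, DMF, 60 °C) to (E)-1-{2,4,6-tris(benzyloxy)-3-[4-(benzyloxy)benzyl]phenyl}-3-[4-(benzyloxy)phenyl]prop-2-en-1-one F6. Treatment of F6 with MgBr2·OEt2 (toluene–Et2O, reflux) should cleave only the ortho ether that is chelated to the ketone and twisted out of the ring plane between the acyl group and the benzyl substituent, and so return 10. The selection principle is reversed: steric acceleration of a chelation-controlled dealkylation in place of steric retardation of an alkylation.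

**Step 7.** During the slow epoxidation of the vinylogous ester, oxygen could also be transferred to the benzylic C–H bonds of the ethers and of the diarylmethane, or to the alkoxy-rich rings.
Fallback, from 12 to 14: 12 would be lithiated at C3 with LiN(iPr)2 in THF at −78 °C and trapped with B(OMe)3 to give dimethyl {5,7-bis(benzyloxy)-8-[4-(benzyloxy)benzyl]-2-[4-(benzyloxy)phenyl]-4-oxo-4H-chromen-3-yl}boronate F7. Oxidation of the C–B bond of F7 with H2O2 in AcOH would give 14, where the route is rejoined.

## Further compounds

F1 | step 4 | [4-(benzyloxy)phenyl]methanol | OCc1ccc(OCc2ccccc2)cc1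
F2 | step 4 | 1-{3-[4-(benzyloxy)benzyl]-2,4,6-trihydroxyphenyl}ethan-1-one | CC(=O)c1c(O)cc(O)c(Cc2ccc(OCc3ccccc3)cc2)c1O
F3 | step 4 | 1-{4,6-bis(benzyloxy)-3-[4-(benzyloxy)benzyl]-2-hydroxyphenyl}ethan-1-one | CC(=O)c1c(OCc2ccccc2)cc(OCc2ccccc2)c(Cc2ccc(OCc3ccccc3)cc2)c1O
F4 | step 3 | (E)-3-[4-(benzyloxy)phenyl]prop-2-enal | O=C/C=C/c1ccc(OCc2ccccc2)cc1
F5 | step 3 | 3-[4-(benzyloxy)benzyl]-6-[(E)-4-(4-(benzyloxy)phenyl)-2-hydroxybut-3-en-1-yl]-4-hydroxy-2H-pyran-2-one (racemic) | OC(/C=C/c1ccc(OCc2ccccc2)cc1)Cc1cc(O)c(Cc2ccc(OCc3ccccc3)cc2)c(=O)o1
F6 | step 5 | (E)-1-{2,4,6-tris(benzyloxy)-3-[4-(benzyloxy)benzyl]phenyl}-3-[4-(benzyloxy)phenyl]prop-2-en-1-one | O=C(/C=C/c1ccc(OCc2ccccc2)cc1)c1c(OCc2ccccc2)cc(OCc2ccccc2)c(Cc2ccc(OCc3ccccc3)cc2)c1OCc1ccccc1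
F7 | step 7 | dimethyl {5,7-bis(benzyloxy)-8-[4-(benzyloxy)benzyl]-2-[4-(benzyloxy)phenyl]-4-oxo-4H-chromen-3-yl}boronate | COB(OC)c1c(-c2ccc(OCc3ccccc3)cc2)oc2c(Cc3ccc(OCc4ccccc4)cc3)c(OCc3ccccc3)cc(OCc3ccccc3)c2c1=O
A1 | alternative 1 | 5,7-dimethoxy-8-(4-methoxybenzyl)-2-(4-methoxyphenyl)chromane-3,4-diol (racemic, 2,3-trans-3,4-cis isomer drawn) | O[C@@H]1[C@H](O)[C@@H](c2ccc(OC)cc2)Oc2c1c(OC)cc(OC)c2Cc1ccc(OC)cc1
A2 | alternative 1 | 2-[1-(4-methoxyphenyl)-2-oxoethoxy]-4,6-dimethoxy-3-(4-methoxybenzyl)benzaldehyde (racemic) | O=CC(Oc1c(C=O)c(OC)cc(OC)c1Cc1ccc(OC)cc1)c1ccc(OC)cc1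
A3 | alternative 1 | samarium diiodide | [Sm+2].[I-].[I-]
A4 | alternative 2 | 7-ethoxy-5-hydroxy-3-methoxy-8-(4-methoxybenzyl)-2-(4-methoxyphenyl)-4H-chromen-4-one | CCOc1cc(O)c2c(=O)c(OC)c(-c3ccc(OC)cc3)oc2c1Cc1ccc(OC)cc1
A5 | alternative 2 | 6-[2-diazo-3-(4-methoxyphenyl)propanoyl]-3-methoxy-2-(4-methoxyphenyl)-4H-pyran-4-one | COc1ccc(CC(=[N+]=[N-])C(=O)c2cc(=O)c(OC)c(-c3ccc(OC)cc3)o2)cc1
A6 | alternative 2 | ethoxyacetylene | CCOC#C
A7 | alternative 3 | methyl 2-bromo-6-hydroxy-4-methoxy-3-(4-methoxybenzyl)benzoate | COC(=O)c1c(O)cc(OC)c(Cc2ccc(OC)cc2)c1Br
A8 | alternative 3 | trimethyl{[1,3-dimethoxy-5-(4-methoxyphenyl)penta-1,3-dien-1-yl]oxy}silane (olefin geometry not specified) | COC(O[Si](C)(C)C)=CC(OC)=CCc1ccc(OC)cc1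
A9 | alternative 3 | methyl 3-bromopropiolate | COC(=O)C#CBr
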